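## Analysis of the target

The target 23 is a flavone, a benzopyran-4-one (rings A and C) carrying an aryl group (ring B) on C2. Ring A is substituted at every position except C6 (5-OH, 7-OMe, 8-OMe), ring C carries a methoxy group on C3, and ring B has the 2',4'-dihydroxy-5'-methoxy pattern, so seven oxygen substituents must be placed, three of them free (O5, O2', O4') and four as methyl ethers. The molecule is flat and achiral, so stereocentres that appear on the way (C2 and C3 of a flavanonol) are transient and need no control. The sensitive groups are the three phenols, two of them on an easily oxidised resorcinol-type ring B, and the enol ether at C3; this argues for carrying the phenols as benzyl ethers and releasing them last under neutral conditions. The difficulty is regiochemistry rather than the skeleton: the 5,7,8-pattern of ring A and the 2',4',5'-pattern of ring B must be fixed unambiguously, and free and methylated oxygens must be kept apart without any selective demethylation. The strategy rests on C3 and C4 of ring C, which are neighbours, both bear oxygen (C3–OMe, C4=O), and one oxidation level below the flavonol form an α-ketol, the product of joining two aldehyde carbons by acyl-anion chemistry, with O1 as a tether between the two halves.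

## Retrosynthetic reasoning

23 from 22: the three O–benzyl bonds at O5, O2' and O4' are cut. Benzyl ethers distinguish the future phenols from the four methyl ethers throughout the route and fall together in one hydrogenolysis, which the methyl ethers, the pyranone and the C3 enol ether should survive.

22 from 21: the O3–CH3 bond is cut. In 21 the C3 hydroxyl is the only free hydroxyl, so a simple O-methylation needs no selectivity.

21 from 19: no bond is cut; the oxidation level is lowered by two electrons. Flavonol 21 is the enol tautomer of the 3,4-dione 20, and 20 is the oxidation product of ketol 19. This converts the aromatic pyranone into a saturated ring that can be made by a carbonyl addition, and it means the two stereocentres of 19 are erased in the forward direction.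

19 from 18: the C3–C4 bond is cut, which is the central disconnection. Both carbons carry oxygen, so both can be aldehydes, and the cut leaves ring A and ring B joined only through the O1–C2 ether of dialdehyde 18. Other cuts were weighed and rejected. Cutting C4–C4a would demand C–C bond formation at a ring carbon flanked by two oxygens. Cutting C2–C1' would demand arylation of a finished chromone. The forward reaction has to couple two electrophilic carbons with reversed polarity and must be a crossed, not a homo, coupling; the O1 tether makes it intramolecular and six-membered. The ketol may form with its carbonyl at C4 (19) or, if the aliphatic aldehyde is the acyl-anion donor, with the carbonyl at C3. Both converge on 21 through the enediol and the oxidation. The donor choice still matters in one respect: an acyl-anion equivalent at C3 has the ring A aryloxide on the neighbouring carbon and could expel it, so the forward conditions must favour C–C bond formation over that fragmentation.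

18 from 17 from 16: functional-group interconversion only. The α-aryl-α-aryloxy aldehyde of 18 is too enolisable to carry through several steps, so both aldehydes are released together at the end from diol 17. Diol 17 comes by hydride reduction of aldehyde ester 16, whose ester group is needed one step earlier.

16 from 6 and 15: the O1–C2 bond is cut. This divides the molecule into halves of similar size, salicylaldehyde 6 (ring A with C4) and α-bromo ester 15 (ring B with C2 and C3). The ester next to the reacting carbon accelerates SN2 displacement by the phenoxide and suppresses ionisation of the electron-rich benzylic position.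

6 from 5, 4, 3 and 1: the C4–C4a bond is cut first. Phenol 5 has a single free ortho position, so a phenol-directed formylation can only give 6. The phenol oxygen of 5 (the future O1) replaces the bromine of 4 by C–O coupling. The benzyloxy group of 4 (the future O5) comes from phenol 3, which arises from aldehyde 1 by aryl migration to oxygen. In this way the 5,7,8-pattern is taken from the substitution pattern of a bought arene.

15 from 14, 13, 11, 10, 9 and 7: the C2–C1' bond is cut between an aryl anion and a two-carbon oxalyl electrophile. The aryl anion comes from bromide 11, made by bromination of 10 at the one position that is para to one benzyloxy group and ortho to the other. Arene 10 is the benzyl ether of phenol 9, obtained from aldehyde 7 by the same aryl migration used for ring A. Keto ester 13 is reduced to mandelate 14 and converted to bromide 15.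

## Alternatives that were turned down

Alternative 1: Both bonds to C4 (C4a–C4 and C4–C3) are cut, and C4 is supplied as carbon monoxide (A4).
- Forward reaction: the ring A iodide 1-(benzyloxy)-2-iodo-4,5-dimethoxy-3-(methoxymethoxy)benzene (A2), A4 and the enolate of the ring B ketone 1-[2,4-bis(benzyloxy)-5-methoxyphenyl]-2-methoxyethan-1-one (A3) would be joined on zerovalent palladium (Pd(dba)2 with the wide-bite-angle bisphosphine Xantphos). Oxidative addition of A2, insertion of A4 and attack of the enolate of A3 on the acylpalladium species would give the open-chain 2-methoxy-1,3-diketone A1; no ring closes at that point. Acid would then remove the methoxymethyl group of A1 and cyclodehydrate it to 22.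
- In its favour: C3 carries its methoxy group from the start in A3. There is no stereochemistry, no redox adjustment and no fragile dialdehyde. The closure of A1 to the flavone is classical. The sequence should be shorter than the chosen one, so on step economy this alternative is the stronger.
- Against it here: the iodine of A2 sits between two alkoxy groups on a very electron-rich ring, so oxidative addition should be slow and the acylpalladium intermediate crowded. The α-methoxy enolate of A3 is hindered. The product A1 is more acidic than A3 and can tie up base and metal. The iodine of A2 must first be placed regioselectively between two oxygens, and A4 is a toxic gas that needs special handling.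
- Comparison: the chosen strategy offers, in place of the shorter sequence, a central step without metal or gas at room temperature. It also forms its bond away from the crowded C4a position, because C4 is already attached to ring A by an unambiguous formylation.

Alternative 2: Ring B is disconnected across C1'–C2' and C5'–C6', a [4+2] retron.
- Forward reaction: the electron-rich diene 1,4-dimethoxy-1,3-bis(trimethylsilyloxy)buta-1,3-diene (A7) would add to the alkyne of 2-ethynyl-3,5,7,8-tetramethoxy-4H-chromen-4-one (A6). Acid work-up would aromatise the adduct by loss of methanol and of the silyl groups and give 2-(2,4-dihydroxy-5-methoxyphenyl)-3,5,7,8-tetramethoxy-4H-chromen-4-one (A5).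
- In its favour: the three oxygens of ring B arrive from A7 in one step without protecting groups, and aromatisation is a strong driving force. On protecting-group economy for ring B this alternative is the stronger.
- Against it here: the alkyne of A6 is activated only through the C2=C3 bond of a chromone that four methoxy groups make electron-rich, so the cycloaddition should be sluggish. The regiochemistry rests on polarisation alone. On aromatisation the ketal carbon must lose its methoxy group and not its silyloxy group to leave O2' free, and nothing secures this. A7 is labile to hydrolysis, and A6 needs its own multistep synthesis. A5 still carries a methyl group on O5, which would have to be removed selectively next to the C3 methoxy group, which also flanks the carbonyl.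
- Comparison: the chosen strategy takes ring B from an aromatic starting material in which each oxygen is already placed. It separates free from methylated oxygens by benzyl ethers, so the selective demethylation that A5 requires is not needed.

Alternative 3: O1–C8a, C4–C4a and O1–C2 are cut, and ring A enters as an aryne.
- Forward reaction: fluoride (CsF) would release 3,5-dimethoxybenzyne from the silyl triflate 3,5-dimethoxy-2-(trimethylsilyl)phenyl trifluoromethanesulfonate (A9). The carboxylate of 3-[2,4-bis(benzyloxy)-5-methoxyphenyl]-2,3-dimethoxyprop-2-enoic acid (A10) would add to the aryne, the resulting aryl anion would take over the acyl group from oxygen, and the phenoxide so formed would displace the β-methoxy group by addition–elimination. This cascade closes ring C and gives 2-[2,4-bis(benzyloxy)-5-methoxyphenyl]-3,5,7-trimethoxy-4H-chromen-4-one (A8).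
- In its favour: A9 and A10 would be joined through three new bonds and one ring in a single mild operation. In bonds formed per step this alternative is clearly the stronger.
- Against it here: regiocontrol of the addition to the aryne from A9 depends on a single methoxy group beside the triple bond. An aryne with oxygen on both flanks, which the 5,7,8-pattern would need, loses that bias, so A8 has hydrogen at C8. The C8 oxygen would have to be added later, for example by 5-O-demethylation, Elbs-type para-hydroxylation and selective methylation, which are several low-yielding steps. Protonation of the aryl anion can compete with the acyl shift, and A10 is a tetrasubstituted enol ether acid that needs its own synthesis.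
- Comparison: the chosen strategy has every ring A oxygen in place before ring C is built, whereas A8 lacks one of them. The price is a longer, stepwise assembly.

Key step: step 14

Assumption: the target is achiral, so stereogenic intermediates are carried as racemates without enantiocontrol; 3-(benzyloxy)-4-methoxybenzaldehyde (the benzyl ether of isovanillin) is taken as a purchased starting material.

## Route

Step 1
Reactants: 1 3-bromo-4,5-dimethoxybenzaldehyde
Product: 3 3-bromo-4,5-dimethoxyphenol, via 3-bromo-4,5-dimethoxyphenyl formate 2 (not isolated)
Conditions: mCPBA, CH2Cl2, 0 °C to rt; then K2CO3 (cat.), MeOH, rt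
Reagents that add atoms: 3-chloroperbenzoic acid, O=C(OO)c1cccc(Cl)c1
Why: Baeyer–Villiger oxidation of an electron-rich benzaldehyde; the para-methoxy group should favour aryl over hydride migration, and the formate is cleaved by methanolysis.

Step 2
Reactants: 3 3-bromo-4,5-dimethoxyphenol
Product: 4 5-(benzyloxy)-1-bromo-2,3-dimethoxybenzene
Conditions: BnBr, K2CO3, DMF, rt
Reagents that add atoms: benzyl bromide, BrCc1ccccc1
Why: Williamson etherification of the only phenol; the benzyl group marks the oxygen that becomes the free 5-OH of the target.

Step 3
Reactants: 4 5-(benzyloxy)-1-bromo-2,3-dimethoxybenzene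
Product: 5 5-(benzyloxy)-2,3-dimethoxyphenol
Conditions: Pd2(dba)3 (2 mol %), t-BuXPhos (8 mol %), KOH, 1,4-dioxane/H2O, 100 °C; then aq. HCl
Reagents that add atoms: potassium hydroxide, [K+].[OH-]
Why: Buchwald–Hartwig-type C–O coupling (hydroxylation of an aryl bromide): oxidative addition to zerovalent palladium, bromide–hydroxide exchange and C–O reductive elimination promoted by the bulky biaryl phosphine; the aryl ethers are inert.

Step 4
Reactants: 5 5-(benzyloxy)-2,3-dimethoxyphenol
Product: 6 6-(benzyloxy)-2-hydroxy-3,4-dimethoxybenzaldehyde
Conditions: MgCl2, Et3N, (CH2O)n, MeCN, reflux; then aq. HCl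
Reagents that add atoms: paraformaldehyde (as formaldehyde), C=O
Why: Casnati–Skattebøl ortho-formylation: the magnesium phenoxide delivers formaldehyde to the single free ortho position (between OH and OBn) and a second formaldehyde oxidises the benzylic alkoxide by hydride transfer; the free para position is not attacked under magnesium control.

Step 5
Reactants: 7 3-(benzyloxy)-4-methoxybenzaldehyde
Product: 9 3-(benzyloxy)-4-methoxyphenol, via 3-(benzyloxy)-4-methoxyphenyl formate 8 (not isolated)
Conditions: mCPBA, CH2Cl2, 0 °C to rt; then K2CO3 (cat.), MeOH, rt
Reagents that add atoms: 3-chloroperbenzoic acid, O=C(OO)c1cccc(Cl)c1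
Why: Baeyer–Villiger oxidation; the coplanar para-methoxy group makes aryl migration reliable, and methanolysis frees the phenol.

Step 6
Reactants: 9 3-(benzyloxy)-4-methoxyphenol
Product: 10 2,4-bis(benzyloxy)-1-methoxybenzene
Conditions: BnBr, K2CO3, DMF, rt
Reagents that add atoms: benzyl bromide, BrCc1ccccc1
Why: Williamson etherification; the two benzyloxy groups now mark the future 2'- and 4'-hydroxyls and the methoxy group the 5'-position.

Step 7
Reactants: 10 2,4-bis(benzyloxy)-1-methoxybenzene
Product: 11 1,5-bis(benzyloxy)-2-bromo-4-methoxybenzene
Conditions: NBS, MeCN, 0 °C to rt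
Reagents that add atoms: N-bromosuccinimide, O=C1CCC(=O)N1Br
Why: Electrophilic aromatic bromination at the position para to one benzyloxy group and ortho to the other; the position between the two benzyloxy groups is shielded and the one next to the methoxy group is activated by a single donor only.

Step 8
Reactants: 11 1,5-bis(benzyloxy)-2-bromo-4-methoxybenzene
Product: 13 ethyl 2-[2,4-bis(benzyloxy)-5-methoxyphenyl]-2-oxoacetate, via [2,4-bis(benzyloxy)-5-methoxyphenyl]lithium 12 (not isolated)
Conditions: n-BuLi, THF, −78 °C; then added to diethyl oxalate (3 equiv), THF, −78 °C; aq. HCl quench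
Reagents that add atoms: diethyl oxalate, CCOC(=O)C(=O)OCC
Why: Bromine–lithium exchange followed by acylation with an oxalate diester; inverse addition to excess oxalate and the cold-stable tetrahedral adduct should hold the reaction at the α-keto ester.

Step 9
Reactants: 13 ethyl 2-[2,4-bis(benzyloxy)-5-methoxyphenyl]-2-oxoacetate
Product: 14 ethyl 2-[2,4-bis(benzyloxy)-5-methoxyphenyl]-2-hydroxyacetate (racemic)
Conditions: NaBH4 (0.3 equiv), EtOH, −20 to 0 °C
Reagents that add atoms: none
Why: Borohydride reduction of the activated ketone of an α-keto ester; substoichiometric hydride and low temperature should leave the ester untouched, and the new stereocentre is formed racemic on purpose.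

Step 10
Reactants: 14 ethyl 2-[2,4-bis(benzyloxy)-5-methoxyphenyl]-2-hydroxyacetate (racemic)
Product: 15 ethyl 2-[2,4-bis(benzyloxy)-5-methoxyphenyl]-2-bromoacetate (racemic)
Conditions: CBr4, PPh3, CH2Cl2, 0 °C; used without storage
Reagents that add atoms: carbon tetrabromide, BrC(Br)(Br)Br
Why: Appel bromination under neutral conditions that spare the benzyl ethers; the adjacent ester disfavours ionisation of the electron-rich benzylic carbon, so the bromide should be handleable for immediate use.

Step 11
Reactants: 6 6-(benzyloxy)-2-hydroxy-3,4-dimethoxybenzaldehyde; 15 ethyl 2-[2,4-bis(benzyloxy)-5-methoxyphenyl]-2-bromoacetate (racemic)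
Product: 16 ethyl 2-[3-(benzyloxy)-2-formyl-5,6-dimethoxyphenoxy]-2-[2,4-bis(benzyloxy)-5-methoxyphenyl]acetate (racemic)
Conditions: K2CO3, DMF, 0 °C to rt
Reagents that add atoms: none
Why: Williamson etherification by SN2 displacement on an α-halo ester, which the neighbouring carbonyl accelerates; the phenoxide is the only competent nucleophile, and the low temperature is meant to prevent aldol closure of the product onto its ortho-formyl group.

Step 12
Reactants: 16 ethyl 2-[3-(benzyloxy)-2-formyl-5,6-dimethoxyphenoxy]-2-[2,4-bis(benzyloxy)-5-methoxyphenyl]acetate (racemic)
Product: 17 2-[3-(benzyloxy)-2-(hydroxymethyl)-5,6-dimethoxyphenoxy]-2-[2,4-bis(benzyloxy)-5-methoxyphenyl]ethan-1-ol (racemic)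
Conditions: LiAlH4, THF, 0 °C; Fieser work-up
Reagents that add atoms: none
Why: Hydride reduction of ester and aldehyde to the two primary alcohols; aryl, benzyl and methyl ethers are inert, and the diol is a stable resting point before the sensitive dialdehyde.

Step 13
Reactants: 17 2-[3-(benzyloxy)-2-(hydroxymethyl)-5,6-dimethoxyphenoxy]-2-[2,4-bis(benzyloxy)-5-methoxyphenyl]ethan-1-ol (racemic)
Product: 18 6-(benzyloxy)-2-{1-[2,4-bis(benzyloxy)-5-methoxyphenyl]-2-oxoethoxy}-3,4-dimethoxybenzaldehyde (racemic)
Conditions: Dess–Martin periodinane (2.5 equiv), CH2Cl2, 0 °C to rt; aq. Na2S2O3/NaHCO3 work-up; crude product used at once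
Reagents that add atoms: none
Why: Dess–Martin oxidation of both primary alcohols without added base, chosen because the α-aryl-α-aryloxy aldehyde enolises easily; the configuration at the ether carbon is irrelevant.

Step 14
Reactants: 18 6-(benzyloxy)-2-{1-[2,4-bis(benzyloxy)-5-methoxyphenyl]-2-oxoethoxy}-3,4-dimethoxybenzaldehyde (racemic)
Product: 19 racemic trans-5-(benzyloxy)-2-[2,4-bis(benzyloxy)-5-methoxyphenyl]-3-hydroxy-7,8-dimethoxychroman-4-one (2R,3R enantiomer drawn)
Conditions: 2-(pentafluorophenyl)-6,7-dihydro-5H-pyrrolo[2,1-c][1,2,4]triazol-2-ium tetrafluoroborate (20 mol %), i-Pr2NEt (20 mol %), toluene (0.02 M), rt, Ar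
Reagents that add atoms: none
Why: The carbene freed from the triazolium salt adds to one aldehyde of 18 and, after proton transfer, gives a Breslow intermediate whose nucleophilic carbon attacks the second formyl group; collapse of the adduct releases the carbene and the ketol. The closest known reaction type is the carbene-catalysed intramolecular benzoin reaction that forms six-membered cyclic ketols. Ring C closes in a 6-exo-trig mode, and the O1 aryl ether holds the two carbonyl carbons six atoms apart, so at high dilution the crossed product is enforced over intermolecular homo-coupling. The new stereocentre at C3 is set relative to C2 under thermodynamic control, since both centres can epimerise through enol and enediol forms in the presence of the amine and the trans isomer with aryl and hydroxyl equatorial should prevail; the result is of no consequence because both centres become sp2 in step 15. If the hindered, electron-rich aryl aldehyde acts as acceptor, the isomeric ketol with the carbonyl at C3 forms first; it is linked to 19 through the enediol and gives the same flavonol, so either ketol or a mixture can be taken on. The selectivity that does matter is C–C bond formation against loss of the ring A aryloxide from a Breslow intermediate on the aliphatic carbon; the weak base, the non-polar solvent, which disfavours ionisation to an aryloxide–azolium pair, and the proximity of the acceptor carbonyl are meant to secure it. Aldol addition of the enolisable aldehyde to the aryl aldehyde is reversible, because the adduct has a quaternary carbon and cannot dehydrate, and should drain into the ketol.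

Step 15
Reactants: 19 racemic trans-5-(benzyloxy)-2-[2,4-bis(benzyloxy)-5-methoxyphenyl]-3-hydroxy-7,8-dimethoxychroman-4-one
Product: 21 5-(benzyloxy)-2-[2,4-bis(benzyloxy)-5-methoxyphenyl]-3-hydroxy-7,8-dimethoxy-4H-chromen-4-one, via chromane-3,4-dione 20 (not isolated)
Conditions: Cu(OAc)2·H2O (2.2 equiv), AcOH/H2O (4:1), 70 °C, Ar
Reagents that add atoms: none
Why: Oxidation of an α-ketol to the 1,2-dione by divalent copper (the benzoin-to-benzil oxidation) through the enediol; dione 20 enolises towards C2 to the aromatic pyranone, which removes both stereocentres, and exclusion of air guards the electron-rich flavonol against oxidative cleavage.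

Step 16
Reactants: 21 5-(benzyloxy)-2-[2,4-bis(benzyloxy)-5-methoxyphenyl]-3-hydroxy-7,8-dimethoxy-4H-chromen-4-one
Product: 22 5-(benzyloxy)-2-[2,4-bis(benzyloxy)-5-methoxyphenyl]-3,7,8-trimethoxy-4H-chromen-4-one
Conditions: MeI, K2CO3, acetone, reflux
Reagents that add atoms: iodomethane, CI
Why: Williamson O-methylation of the acidic flavonol hydroxyl, the only free hydroxyl in 21.

Step 17
Reactants: 22 5-(benzyloxy)-2-[2,4-bis(benzyloxy)-5-methoxyphenyl]-3,7,8-trimethoxy-4H-chromen-4-one
Product: 23 5,2',4'-trihydroxy-3,7,8,5'-tetramethoxyflavone
Conditions: H2 (1 atm), 10% Pd/C, EtOAc/MeOH, rt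
Reagents that add atoms: none
Why: Catalytic hydrogenolysis of the three benzyl ethers under neutral conditions; the methyl ethers and the tetrasubstituted C2=C3 bond of the 3-methoxyflavone should be untouched at atmospheric pressure.

## Compound list

1 | 3-bromo-4,5-dimethoxybenzaldehyde | COc1cc(C=O)cc(Br)c1OC | starting material
2 | 3-bromo-4,5-dimethoxyphenyl formate | COc1cc(OC=O)cc(Br)c1OC | intermediate
3 | 3-bromo-4,5-dimethoxyphenol | COc1cc(O)cc(Br)c1OC | intermediate
4 | 5-(benzyloxy)-1-bromo-2,3-dimethoxybenzene | COc1cc(OCc2ccccc2)cc(Br)c1OC | intermediate
5 | 5-(benzyloxy)-2,3-dimethoxyphenol | COc1cc(OCc2ccccc2)cc(O)c1OC | intermediate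
6 | 6-(benzyloxy)-2-hydroxy-3,4-dimethoxybenzaldehyde | COc1cc(OCc2ccccc2)c(C=O)c(O)c1OC | intermediate
7 | 3-(benzyloxy)-4-methoxybenzaldehyde | COc1ccc(C=O)cc1OCc1ccccc1 | starting material
8 | 3-(benzyloxy)-4-methoxyphenyl formate | COc1ccc(OC=O)cc1OCc1ccccc1 | intermediate
9 | 3-(benzyloxy)-4-methoxyphenol | COc1ccc(O)cc1OCc1ccccc1 | intermediate
10 | 2,4-bis(benzyloxy)-1-methoxybenzene | COc1ccc(OCc2ccccc2)cc1OCc1ccccc1 | intermediate
11 | 1,5-bis(benzyloxy)-2-bromo-4-methoxybenzene | COc1cc(Br)c(OCc2ccccc2)cc1OCc1ccccc1 | intermediate
12 | [2,4-bis(benzyloxy)-5-methoxyphenyl]lithium | [Li]c1cc(OC)c(OCc2ccccc2)cc1OCc1ccccc1 | intermediate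
13 | ethyl 2-[2,4-bis(benzyloxy)-5-methoxyphenyl]-2-oxoacetate | CCOC(=O)C(=O)c1cc(OC)c(OCc2ccccc2)cc1OCc1ccccc1 | intermediate
14 | ethyl 2-[2,4-bis(benzyloxy)-5-methoxyphenyl]-2-hydroxyacetate (racemic) | CCOC(=O)C(O)c1cc(OC)c(OCc2ccccc2)cc1OCc1ccccc1 | intermediate
15 | ethyl 2-[2,4-bis(benzyloxy)-5-methoxyphenyl]-2-bromoacetate (racemic) | CCOC(=O)C(Br)c1cc(OC)c(OCc2ccccc2)cc1OCc1ccccc1 | intermediate
16 | ethyl 2-[3-(benzyloxy)-2-formyl-5,6-dimethoxyphenoxy]-2-[2,4-bis(benzyloxy)-5-methoxyphenyl]acetate (racemic) | CCOC(=O)C(Oc1c(OC)c(OC)cc(OCc2ccccc2)c1C=O)c1cc(OC)c(OCc2ccccc2)cc1OCc1ccccc1 | intermediate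
17 | 2-[3-(benzyloxy)-2-(hydroxymethyl)-5,6-dimethoxyphenoxy]-2-[2,4-bis(benzyloxy)-5-methoxyphenyl]ethan-1-ol (racemic) | OCC(Oc1c(OC)c(OC)cc(OCc2ccccc2)c1CO)c1cc(OC)c(OCc2ccccc2)cc1OCc1ccccc1 | intermediate
18 | 6-(benzyloxy)-2-{1-[2,4-bis(benzyloxy)-5-methoxyphenyl]-2-oxoethoxy}-3,4-dimethoxybenzaldehyde (racemic) | O=CC(Oc1c(OC)c(OC)cc(OCc2ccccc2)c1C=O)c1cc(OC)c(OCc2ccccc2)cc1OCc1ccccc1 | intermediate
19 | racemic trans-5-(benzyloxy)-2-[2,4-bis(benzyloxy)-5-methoxyphenyl]-3-hydroxy-7,8-dimethoxychroman-4-one (2R,3R enantiomer drawn) | COc1cc([C@H]2Oc3c(OC)c(OC)cc(OCc4ccccc4)c3C(=O)[C@@H]2O)c(OCc2ccccc2)cc1OCc1ccccc1 | intermediate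
20 | 5-(benzyloxy)-2-[2,4-bis(benzyloxy)-5-methoxyphenyl]-7,8-dimethoxychromane-3,4-dione (racemic) | COc1cc(C2Oc3c(OC)c(OC)cc(OCc4ccccc4)c3C(=O)C2=O)c(OCc2ccccc2)cc1OCc1ccccc1 | intermediate
21 | 5-(benzyloxy)-2-[2,4-bis(benzyloxy)-5-methoxyphenyl]-3-hydroxy-7,8-dimethoxy-4H-chromen-4-one | COc1cc(-c2oc3c(OC)c(OC)cc(OCc4ccccc4)c3c(=O)c2O)c(OCc2ccccc2)cc1OCc1ccccc1 | intermediate
22 | 5-(benzyloxy)-2-[2,4-bis(benzyloxy)-5-methoxyphenyl]-3,7,8-trimethoxy-4H-chromen-4-one | COc1cc(-c2oc3c(OC)c(OC)cc(OCc4ccccc4)c3c(=O)c2OC)c(OCc2ccccc2)cc1OCc1ccccc1 | intermediate
23 | 5,2',4'-trihydroxy-3,7,8,5'-tetramethoxyflavone | COc1cc(-c2oc3c(OC)c(OC)cc(O)c3c(=O)c2OC)c(O)cc1O | target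

## Step count and least certain steps

Total: 17 steps. Longest linear sequence: 13 steps (7 to 23, steps 5–17). The ring A arm (steps 1–4) joins at step 11.

Step 14 (key step). The most likely failure is fragmentation in place of ring closure. The carbene should add most readily to the more electrophilic aliphatic aldehyde, and the Breslow intermediate formed there has the ring A aryloxide on the adjacent carbon. Expulsion of that aryloxide (an ortho-formyl phenoxide is a fair leaving group), followed by acyl transfer, would break the O1–C2 bond. Slow carbene addition to the doubly ortho-substituted aryl aldehyde would make this worse.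
Fallback, reductive rather than redox-neutral coupling: from 18, SmI2 (divalent samarium, THF, −78 °C) should reduce the aryl aldehyde first to its ketyl, which adds to the aliphatic aldehyde. No carbanion character then develops at C3 and the aryloxide stays in place. This pinacol cyclisation should give 5-(benzyloxy)-2-[2,4-bis(benzyloxy)-5-methoxyphenyl]-7,8-dimethoxychromane-3,4-diol F1 as a mixture of diastereomers. Swern oxidation of both carbinols of F1 (DMSO, (COCl)2; Et3N) leads to dione 20, which tautomerises, and the route is rejoined at 21.

Step 13. The likely failure is loss of the dialdehyde during its formation and handling, through enolisation of the α-aryl-α-aryloxy aldehyde, aldol closure onto the aryl aldehyde, hydration or air oxidation.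
Fallback, staged unmasking: from 17, MnO2 in CH2Cl2 should oxidise only the benzylic alcohol and give the stable hydroxy aldehyde 6-(benzyloxy)-2-{1-[2,4-bis(benzyloxy)-5-methoxyphenyl]-2-hydroxyethoxy}-3,4-dimethoxybenzaldehyde F2, which can be purified and stored. The remaining primary alcohol is then oxidised on its own with TEMPO/PhI(OAc)2 immediately before the carbene step, which returns to 18.

Step 11. The likely failures are solvolysis or decomposition of the electron-rich benzylic bromide before the hindered, hydrogen-bonded phenoxide reacts, and base-induced Darzens or aldol reactions of the α-bromo ester or of the product with the formyl group.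
Fallback, redox condensation in place of SN2 on an isolated halide: from 14 and 6, a Mitsunobu reaction (PPh3, DIAD, THF, 0 °C to rt) couples the mandelate directly with the acidic salicylaldehyde phenol and returns to 16. This fallback makes no new compound (F0).

Step 15. The likely failures are ring contraction of the ketol by α-ketol rearrangement to a benzofuranone, acid-promoted opening at C2 next to the electron-rich ring B, or oxidative degradation of the flavonol by copper and adventitious oxygen.
Fallback, methylation before dehydrogenation: from 19, MeI and Ag2O (CH2Cl2, rt) should give racemic trans-5-(benzyloxy)-2-[2,4-bis(benzyloxy)-5-methoxyphenyl]-3,7,8-trimethoxychroman-4-one F3. Dehydrogenation of this flavanone with DDQ (1,4-dioxane, reflux) introduces the C2=C3 bond and returns to 22, bypassing 21.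

Step 8. The likely failures are double addition of the aryllithium to the oxalate or to the keto ester, and anionic rearrangement of the ortho-benzyloxy aryllithium if the temperature rises.
Fallback, electrophilic substitution in place of organolithium chemistry: from 10, a Friedel–Crafts hydroxyalkylation with ethyl glyoxylate catalysed by Yb(OTf)3 (CH2Cl2, rt) should attack the same ring position as the bromination and give mandelate 14 directly, where the route is rejoined. This fallback makes no new compound (F0).

## Further compounds

F1 | step 14 | 5-(benzyloxy)-2-[2,4-bis(benzyloxy)-5-methoxyphenyl]-7,8-dimethoxychromane-3,4-diol (racemic, mixture of diastereomers) | COc1cc(C2Oc3c(OC)c(OC)cc(OCc4ccccc4)c3C(O)C2O)c(OCc2ccccc2)cc1OCc1ccccc1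
F2 | step 13 | 6-(benzyloxy)-2-{1-[2,4-bis(benzyloxy)-5-methoxyphenyl]-2-hydroxyethoxy}-3,4-dimethoxybenzaldehyde (racemic) | OCC(Oc1c(OC)c(OC)cc(OCc2ccccc2)c1C=O)c1cc(OC)c(OCc2ccccc2)cc1OCc1ccccc1
F0 | step 11 | none | none
F3 | step 15 | racemic trans-5-(benzyloxy)-2-[2,4-bis(benzyloxy)-5-methoxyphenyl]-3,7,8-trimethoxychroman-4-one (2R,3R enantiomer drawn) | COc1cc([C@H]2Oc3c(OC)c(OC)cc(OCc4ccccc4)c3C(=O)[C@@H]2OC)c(OCc2ccccc2)cc1OCc1ccccc1
F0 | step 8 | none | none
A1 | alternative 1 | 1-[6-(benzyloxy)-3,4-dimethoxy-2-(methoxymethoxy)phenyl]-3-[2,4-bis(benzyloxy)-5-methoxyphenyl]-2-methoxypropane-1,3-dione (racemic, enolisable) | COCOc1c(C(=O)C(OC)C(=O)c2cc(OC)c(OCc3ccccc3)cc2OCc2ccccc2)c(OCc2ccccc2)cc(OC)c1OC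
A2 | alternative 1 | 1-(benzyloxy)-2-iodo-4,5-dimethoxy-3-(methoxymethoxy)benzene | COCOc1c(I)c(OCc2ccccc2)cc(OC)c1OC
A3 | alternative 1 | 1-[2,4-bis(benzyloxy)-5-methoxyphenyl]-2-methoxyethan-1-one | COCC(=O)c1cc(OC)c(OCc2ccccc2)cc1OCc1ccccc1
A4 | alternative 1 | carbon monoxide | [C-]#[O+]
A5 | alternative 2 | 2-(2,4-dihydroxy-5-methoxyphenyl)-3,5,7,8-tetramethoxy-4H-chromen-4-one | COc1cc(-c2oc3c(OC)c(OC)cc(OC)c3c(=O)c2OC)c(O)cc1O
A6 | alternative 2 | 2-ethynyl-3,5,7,8-tetramethoxy-4H-chromen-4-one | C#Cc1oc2c(OC)c(OC)cc(OC)c2c(=O)c1OC
A7 | alternative 2 | 1,4-dimethoxy-1,3-bis(trimethylsilyloxy)buta-1,3-diene | COC=C(O[Si](C)(C)C)C=C(OC)O[Si](C)(C)C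
A8 | alternative 3 | 2-[2,4-bis(benzyloxy)-5-methoxyphenyl]-3,5,7-trimethoxy-4H-chromen-4-one | COc1cc(OC)c2c(=O)c(OC)c(-c3cc(OC)c(OCc4ccccc4)cc3OCc3ccccc3)oc2c1
A9 | alternative 3 | 3,5-dimethoxy-2-(trimethylsilyl)phenyl trifluoromethanesulfonate | COc1cc(OC)c([Si](C)(C)C)c(OS(=O)(=O)C(F)(F)F)c1
A10 | alternative 3 | 3-[2,4-bis(benzyloxy)-5-methoxyphenyl]-2,3-dimethoxyprop-2-enoic acid (alkene geometry not specified) | COC(C(=O)O)=C(OC)c1cc(OC)c(OCc2ccccc2)cc1OCc1ccccc1
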